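**Retrosynthetic overview**

1. Ring C (dihydropyran O12–C13–C18–C19–C10=C11) is closed last. The anomeric acetate on C13 and the tertiary hydroxyl O26 on C24 are 1,3-related across C18, so one acyloxycarbenium ion at C13 can form C13–C18 and, through its own acetate as a six-membered acetoxonium ion, C24–O26.
2. The precursor is the tricyclic (E)-enol formate 24. Its enol geometry (O12 cis to C19) is set by hydride addition to the ketene derived from acid 20, followed by O-formylation.
3. Ring B (oxepane) is closed by C7–O8–C9 etherification on a cyclic sulfate, which also distinguishes C7 from C5.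
4. Ring D (methylcycloheptene) comes from ring-closing metathesis; it is trans-fused to the cyclopropane because C19 and C22 are trans on C20–C21 in the target SMILES. C19 is set by an iridium-catalysed allylic alkylation with malonate (C9, C10, C11).
5. Ring A (cyclopropane) is made first by organocatalytic cyclopropanation of a dienal with dimethyl bromomalonate. Ring order: A, D, B, C.

Key step: step 15

Remark: atom labels (C5, O8, C13 …) are the heavy-atom positions of the target SMILES; on the cyclopropane C7 (on C6) is cis to C19 (on C20), and C5 is cis to C22 (on C21).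

Assumption: the (Sa,S,S)-phosphoramidite is taken as the ligand antipode that gives (S)-C19 in 11; if the sense of induction is opposite on this substrate, its mirror image is used.

**Route**

Step 1
Reactants: 1 4-methylpent-4-en-1-ol
Product: 3 (2E)-6-methylhepta-2,6-dienal, via 4-methylpent-4-enal 2 (not isolated)
Conditions: TEMPO (10 mol%), PhI(OAc)2 (1.1 equiv), CH2Cl2, rt; then Ph3P=CHCHO (1.1 equiv), 40 °C
Reagents that add atoms: (triphenylphosphoranylidene)acetaldehyde, O=CC=P(c1ccccc1)(c1ccccc1)c1ccccc1
Why: Oxoammonium (TEMPO) oxidation gives the volatile aldehyde, which is homologated in the same flask by a Wittig reaction with the formyl-stabilised ylide; stabilised ylides give the (E)-enal and the isopropenyl group is inert.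

Step 2
Reactants: 3 (2E)-6-methylhepta-2,6-dienal; 4 dimethyl bromomalonate
Product: 5 dimethyl (2R,3R)-2-formyl-3-(3-methylbut-3-en-1-yl)cyclopropane-1,1-dicarboxylate
Conditions: (S)-α,α-diphenylprolinol trimethylsilyl ether (20 mol%), 2,6-lutidine (1.1 equiv), CH2Cl2, 0 °C → rt
Reagents that add atoms: none
Why: Organocatalytic Michael-initiated ring closure: the bromomalonate anion adds to the iminium ion on the face opposite the diarylsilyloxymethyl group (sets C21) and the enamine then displaces bromide 3-exo-tet, closing ring A with the formyl group and the side chain trans (sets C20).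

Step 3
Reactants: 5 cyclopropane aldehyde
Product: 6 dimethyl (2R,3R)-2-[(1E)-3-ethoxy-3-oxoprop-1-en-1-yl]-3-(3-methylbut-3-en-1-yl)cyclopropane-1,1-dicarboxylate
Conditions: (EtO)2P(O)CH2CO2Et, LiCl, iPr2NEt, MeCN, 0 °C → rt
Reagents that add atoms: triethyl phosphonoacetate, CCOC(=O)CP(=O)(OCC)OCC
Why: Masamune–Roush Horner–Wadsworth–Emmons olefination under mild base gives the (E)-enoate without epimerising the cyclopropyl aldehyde.

Step 4
Reactants: 6 enoate triester
Product: 7 (2E)-3-[(1R,3R)-2,2-bis(hydroxymethyl)-3-(3-methylbut-3-en-1-yl)cyclopropyl]prop-2-en-1-ol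
Conditions: iBu2AlH (7 equiv), CH2Cl2, −78 → 0 °C; aq. KNaC4H4O6
Reagents that add atoms: none
Why: iBu2AlH reduces the conjugated ester 1,2 to the allylic alcohol and both cyclopropane esters to hydroxymethyl groups, which removes the acceptor groups that would let a low-valent metal open the vinylcyclopropane in step 7.

Step 5
Reactants: 7 triol
Product: 8 (2E)-3-[(1R,2R)-6,6-dimethyl-2-(3-methylbut-3-en-1-yl)-5,7-dioxaspiro[2.5]octan-1-yl]prop-2-en-1-ol
Conditions: Me2C(OMe)2, PPTS (5 mol%), CH2Cl2, rt; then MeOH, rt
Reagents that add atoms: 2,2-dimethoxypropane, COC(C)(C)OC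
Why: Acid-catalysed transketalisation closes the six-membered 1,3-dioxane on the geminal hydroxymethyl pair (C5, C7), and any mixed ketal on the allylic hydroxyl is cleaved by the methanol treatment.

Step 6
Reactants: 8 acetonide allylic alcohol
Product: 9 (2E)-3-[(1R,2R)-6,6-dimethyl-2-(3-methylbut-3-en-1-yl)-5,7-dioxaspiro[2.5]octan-1-yl]prop-2-en-1-yl methyl carbonate
Conditions: ClCO2Me, pyridine, CH2Cl2, 0 °C
Reagents that add atoms: methyl chloroformate, COC(=O)Cl
Why: Acylation of the only free hydroxyl gives the linear allylic carbonate required for iridium-catalysed allylic substitution.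

Step 7
Reactants: 9 allylic methyl carbonate; 10 dimethyl malonate
Product: 11 dimethyl 2-{(1S)-1-[(1R,2R)-6,6-dimethyl-2-(3-methylbut-3-en-1-yl)-5,7-dioxaspiro[2.5]octan-1-yl]prop-2-en-1-yl}propanedioate
Conditions: [Ir(cod)Cl]2 (2 mol%), (Sa,S,S)-O,O'-(1,1'-binaphthyl-2,2'-diyl) N,N-bis(1-phenylethyl)phosphoramidite (4 mol%), TBD (8 mol%), THF, rt
Reagents that add atoms: none
Why: Iridium-catalysed asymmetric allylic alkylation under salt-free conditions (methoxide released from the carbonate deprotonates the malonate) gives the branched product, and the cyclometallated phosphoramidite complex controls the new C19 stereocentre by directing the malonate to one face of the substituted allyl terminus.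

Step 8
Reactants: 11 diene malonate
Product: 12 dimethyl 2-[4,2',2'-trimethylspiro[bicyclo[5.1.0]oct-3-ene-8,5'-[1,3]dioxan]-2-yl]propanedioate (ring D closed; trans-fused cyclopropane)
Conditions: second-generation Hoveyda–Grubbs catalyst (H2IMes)Cl2Ru=CH(C6H4-2-OiPr) (10 mol%), toluene (2 mM), 80 °C, Ar sparge
Reagents that add atoms: none
Why: Ring-closing metathesis of the C18 vinyl group with the 1,1-disubstituted isopropenyl terminus closes the trisubstituted cycloheptene, driven by loss of ethene at high dilution; no stereocentre is formed and the trans ring fusion is already fixed by the cyclopropane.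

Step 9
Reactants: 12 cycloheptene malonate
Product: 13 2-[4,2',2'-trimethylspiro[bicyclo[5.1.0]oct-3-ene-8,5'-[1,3]dioxan]-2-yl]propane-1,3-diol
Conditions: LiAlH4, THF, 0 °C → rt
Reagents that add atoms: none
Why: Hydride reduction of both malonate esters gives the 2-substituted propane-1,3-diol whose two arms become C9 and C11.

Step 10
Reactants: 13 1,3-diol
Product: 14 5-[4,2',2'-trimethylspiro[bicyclo[5.1.0]oct-3-ene-8,5'-[1,3]dioxan]-2-yl]-1,3,2-dioxathiane 2,2-dioxide (cyclic sulfate)
Conditions: SO2(imidazol-1-yl)2, NaH, THF, −20 °C → rt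
Reagents that add atoms: 1,1'-sulfonyldiimidazole, O=S(=O)(n1ccnc1)n1ccnc1
Why: Double O-sulfonylation of the 1,3-diol by the sulfuryl-transfer reagent closes the six-membered cyclic sulfate, a 1,3-dielectrophile made here without the alkene-cleaving ruthenium oxidation of a cyclic sulfite.

Step 11
Reactants: 14 cyclic sulfate acetonide
Product: 15 [2-(2,2-dioxo-1,3,2-dioxathian-5-yl)-4-methylbicyclo[5.1.0]oct-3-ene-8,8-diyl]dimethanol
Conditions: AcOH–H2O–THF (3:1:1), 35 °C
Reagents that add atoms: none
Why: Mild aqueous acid hydrolyses the ketal, while the six-membered cyclic sulfate and the trisubstituted alkene should tolerate dilute acetic acid at this temperature.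

Step 12
Reactants: 15 diol cyclic sulfate
Product: 18 tricyclic hydroxymethyl oxepane acetate (ring B closed; C5–OAc; C10–CH2OH; C10 epimers), via disodium alkoxide sulfate 16 (not isolated), via sodium sulfate monoester acetate 17 (not isolated)
Conditions: NaH (2.2 equiv), THF (5 mM), 0 °C → rt; then Ac2O, rt; then H2SO4 (cat.), H2O (2 equiv), THF, rt
Reagents that add atoms: acetic anhydride, CC(=O)OC(C)=O
Why: Intramolecular Williamson-type opening of the cyclic sulfate (7-exo-tet) by the alkoxide on C7, the only hydroxymethyl group cis to C19 on the cyclopropane, closes ring B and so distinguishes C7 from C5; the remaining C5 alkoxide is acetylated, acid hydrolysis of the sulfate monoester frees C11–OH, and the C10 epimers converge later when C10 becomes trigonal.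

Step 13
Reactants: 18 tricyclic alcohol
Product: 20 tricyclic carboxylic acid (C11 = CO2H; C10 epimers), via aldehyde 19 (not isolated)
Conditions: TEMPO (20 mol%), PhI(OAc)2 (2.2 equiv), MeCN–H2O (1:1), rt
Reagents that add atoms: water, O
Why: TEMPO/PhI(OAc)2 oxidation in aqueous acetonitrile takes the primary alcohol through the aldehyde hydrate to the acid without affecting the alkene, the cyclopropane or the acetate.

Step 14
Reactants: 20 tricyclic carboxylic acid
Product: 24 tricyclic (E)-enol formate (key-step precursor), via acid chloride 21 (not isolated), via ketene 22 (not isolated), via potassium enolate 23 (not isolated)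
Conditions: Me2C=C(Cl)NMe2, CH2Cl2, 0 °C; Et3N, Et2O, rt, filtration under Ar; inverse addition to K[sBu3BH] (1.05 equiv), THF, −78 °C; then HCO2COtBu, −78 °C
Reagents that add atoms: formic pivalic anhydride, O=COC(=O)C(C)(C)C
Why: Neutral acid-chloride formation, dehydrochlorination to the ketene and hydride addition to the ketene carbonyl (as in the reduction of ketenes to aldehyde enolates and the in-plane addition of organolithiums to unsymmetrical ketenes): the hydride should reach C11 in the plane of the ketene substituents from the C9 side, because the equatorial C18 screens the C19 side, so O12 ends cis to C19, and O-formylation of the potassium enolate fixes this (E)-geometry.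

Step 15
Reactants: 24 tricyclic (E)-enol formate
Product: 27 target CNP0250836.2, via acyloxycarbenium triflate 25 (not isolated), via dioxanylium triflate 26 (not isolated)
Conditions: Ac2O (1.5 equiv), Me3SiOTf (1.1 equiv), 2,6-di-tert-butyl-4-methylpyridine, CH2Cl2, −78 → −40 °C; then H2O–THF, −40 → 0 °C; aq. NaHCO3
Reagents that add atoms: acetic anhydride, CC(=O)OC(C)=O; water, O
Why: Proposed new method: Acetyl triflate (from Ac2O and Me3SiOTf) acetylates the formate carbonyl oxygen of 24 to the acyloxy-oxocarbenium ion 25, whose C13 is attacked by C18 of the C18=C24 alkene, and the tertiary, non-cyclopropylcarbinyl cation left at C24 is captured by the carbonyl oxygen of the new acetate to give the 2-methyl-1,3-dioxan-2-ylium ion 26, which water opens to the hydroxy acetate. The closest known reactions are Prins cyclisations of acyloxycarbenium ions generated from acylals and of oxocarbenium ions from α-acetoxy ethers, the cationic [4+2] addition of N-acyliminium ions to alkenes, and the hydrolysis of acetoxonium ions in the Woodward–Prévost hydroxylation; what is untested is an alkoxy(acyloxy)carbenium ion made from a formate. Ring C closes by a 6-exo cation–olefin closure (C13–C18, cation exocyclic at C24) and the transient dioxanylium ring by six-membered O-attack on C24. C18 is set by the tether, since C13 hangs from C10 on C19 and reaches only the C10 face of the alkene (cis C18–C19 fusion); C24 is set by delivery of the acetate oxygen on the face that already carries C13 (syn addition, O26 cis to C13); C13 is set by a chair-like closure with the acetoxy group pseudo-equatorial, which gives the trans-fused dioxanylium ion and the anomerically favoured acetate (H13 trans to H18). The step needs C-attack at C18 rather than C24 (Markovnikov polarity and the six-membered ring secure it) and acetylation at the formate oxygen rather than at O8, the C5 acetate or the enol carbon, for which the (E)-enol formate holds C13 next to the equatorial C18 and a near-stoichiometric charge of acetyl triflate at −78 °C with a hindered pyridine is used. Under the acidic quench the hemiorthoester should expel the more basic tertiary oxygen O26, leaving the acetyl group on O14.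

**Compound list**

1 | 4-methylpent-4-en-1-ol | CC(=C)CCCO | starting material
2 | 4-methylpent-4-enal | CC(=C)CCC=O | intermediate
3 | (2E)-6-methylhepta-2,6-dienal | CC(=C)CC/C=C/C=O | intermediate
4 | dimethyl bromomalonate | COC(=O)C(Br)C(=O)OC | starting material
5 | dimethyl (2R,3R)-2-formyl-3-(3-methylbut-3-en-1-yl)cyclopropane-1,1-dicarboxylate | COC(=O)C1(C(=O)OC)[C@H](C=O)[C@H]1CCC(C)=C | intermediate
6 | dimethyl (2R,3R)-2-[(1E)-3-ethoxy-3-oxoprop-1-en-1-yl]-3-(3-methylbut-3-en-1-yl)cyclopropane-1,1-dicarboxylate | COC(=O)C1(C(=O)OC)[C@H](/C=C/C(=O)OCC)[C@H]1CCC(C)=C | intermediate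
7 | (2E)-3-[(1R,3R)-2,2-bis(hydroxymethyl)-3-(3-methylbut-3-en-1-yl)cyclopropyl]prop-2-en-1-ol | OCC1(CO)[C@H](/C=C/CO)[C@H]1CCC(C)=C | intermediate
8 | (2E)-3-[(1R,2R)-6,6-dimethyl-2-(3-methylbut-3-en-1-yl)-5,7-dioxaspiro[2.5]octan-1-yl]prop-2-en-1-ol | CC1(C)OCC2(CO1)[C@H](/C=C/CO)[C@H]2CCC(C)=C | intermediate
9 | (2E)-3-[(1R,2R)-6,6-dimethyl-2-(3-methylbut-3-en-1-yl)-5,7-dioxaspiro[2.5]octan-1-yl]prop-2-en-1-yl methyl carbonate | CC1(C)OCC2(CO1)[C@H](/C=C/COC(=O)OC)[C@H]2CCC(C)=C | intermediate
10 | dimethyl malonate | COC(=O)CC(=O)OC | starting material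
11 | dimethyl 2-{(1S)-1-[(1R,2R)-6,6-dimethyl-2-(3-methylbut-3-en-1-yl)-5,7-dioxaspiro[2.5]octan-1-yl]prop-2-en-1-yl}propanedioate | CC1(C)OCC2(CO1)[C@H]([C@H](C=C)C(C(=O)OC)C(=O)OC)[C@H]2CCC(C)=C | intermediate
12 | dimethyl 2-[4,2',2'-trimethylspiro[bicyclo[5.1.0]oct-3-ene-8,5'-[1,3]dioxan]-2-yl]propanedioate; cyclopropane trans-fused to the cycloheptene, C19–H anti to C20–H, configuration as in the SMILES | CC1(C)OCC2(CO1)[C@@H]3[C@@H](C(C(=O)OC)C(=O)OC)C=C(C)CC[C@@H]23 | intermediate
13 | 2-[4,2',2'-trimethylspiro[bicyclo[5.1.0]oct-3-ene-8,5'-[1,3]dioxan]-2-yl]propane-1,3-diol; ring stereochemistry as in 12 | CC1(C)OCC2(CO1)[C@@H]3[C@@H](C(CO)CO)C=C(C)CC[C@@H]23 | intermediate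
14 | 5-[4,2',2'-trimethylspiro[bicyclo[5.1.0]oct-3-ene-8,5'-[1,3]dioxan]-2-yl]-1,3,2-dioxathiane 2,2-dioxide; ring stereochemistry as in 12 | CC1(C)OCC2(CO1)[C@@H]3[C@@H](C4COS(=O)(=O)OC4)C=C(C)CC[C@@H]23 | intermediate
15 | [2-(2,2-dioxo-1,3,2-dioxathian-5-yl)-4-methylbicyclo[5.1.0]oct-3-ene-8,8-diyl]dimethanol; ring stereochemistry as in 12 | OCC1(CO)[C@@H]2[C@@H](C3COS(=O)(=O)OC3)C=C(C)CC[C@@H]12 | intermediate
16 | disodium salt of the cyclised alkoxide sulfate: oxepane C6–C7–O8–C9–C10–C19–C20 closed, C5–O(−), C11–OSO3(−), C10 epimers | [Na+].[Na+].[O-]C[C@@]12COCC(COS(=O)(=O)[O-])[C@H]3C=C(C)CC[C@@H]2[C@H]13 | intermediate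
17 | sodium salt of the C5 acetate C11 sulfate monoester, C10 epimers | [Na+].CC(=O)OC[C@@]12COCC(COS(=O)(=O)[O-])[C@H]3C=C(C)CC[C@@H]2[C@H]13 | intermediate
18 | tricyclic alcohol: cyclopropane cis-fused to the oxepane and trans-fused to the 4-methylcycloheptene, C6–CH2OAc, C10–CH2OH, C10 epimers | CC(=O)OC[C@@]12COCC(CO)[C@H]3C=C(C)CC[C@@H]2[C@H]13 | intermediate
19 | tricyclic aldehyde (C11 = CHO), C10 epimers | CC(=O)OC[C@@]12COCC(C=O)[C@H]3C=C(C)CC[C@@H]2[C@H]13 | intermediate
20 | tricyclic carboxylic acid (C11 = CO2H), C10 epimers | CC(=O)OC[C@@]12COCC(C(=O)O)[C@H]3C=C(C)CC[C@@H]2[C@H]13 | intermediate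
21 | tricyclic acid chloride, C10 epimers | CC(=O)OC[C@@]12COCC(C(=O)Cl)[C@H]3C=C(C)CC[C@@H]2[C@H]13 | intermediate
22 | tricyclic ketene (C10=C11=O) | CC(=O)OC[C@@]12COCC(=C=O)[C@H]3C=C(C)CC[C@@H]2[C@H]13 | intermediate
23 | potassium (E)-enolate, O12 cis to C19 | [K+].CC(=O)OC[C@@]12COC/C(=C/[O-])[C@H]3C=C(C)CC[C@@H]2[C@H]13 | intermediate
24 | tricyclic (E)-enol formate with the methylcycloheptene, O12 cis to C19 (key-step precursor) | CC(=O)OC[C@@]12COC/C(=C/OC=O)[C@H]3C=C(C)CC[C@@H]2[C@H]13 | intermediate
25 | acetoxy(enoloxy)carbenium triflate at C13 | CC(=O)OC[C@@]12COC/C(=C/[O+]=COC(C)=O)[C@H]3C=C(C)CC[C@@H]2[C@H]13.[O-]S(=O)(=O)C(F)(F)F | intermediate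
26 | tetracyclic 2-methyl-1,3-dioxan-2-ylium triflate bridging C13 and C24 | CC(=O)OC[C@@]12COCC3=CO[C@H](OC(C)=[O+]5)[C@@H]4[C@H]3[C@@H]1[C@H]2CC[C@@]45C.[O-]S(=O)(=O)C(F)(F)F | intermediate
27 | CNP0250836.2 | CC(=O)OC[C@@]12COCC3=CO[C@H](OC(C)=O)[C@@H]4[C@H]3[C@@H]1[C@H]2CC[C@]4(C)O | target

**Step count and risks**

Total step count: 15. Longest linear sequence: 15 steps (from 1; fully linear).

Steps most likely to fail:

1. Step 15 (Proposed new method). The acyloxycarbenium ion may be diverted before it closes onto C18=C24: acetyl transfer to O8 with opening of the oxepane at the cyclopropylcarbinyl C7, C-acetylation of the enol ether, or collapse of the hemiorthoester toward the tertiary acetate. Fallback with known reactions, setting out from acid 20: the enolate 23 is generated as in step 14 and trapped with COCl2 and then PhSeH/pyridine to give the enol Se-phenyl selenocarbonate F1. Photo-initiated phenylselenyl group-transfer cyclisation of the alkoxycarbonyl radical ((Bu3Sn)2 cat., hν, benzene) closes 6-exo onto C18 and gives the enol lactone tertiary selenide F2. Reductive acetylation (iBu2AlH, −78 °C; then Ac2O, pyridine, DMAP, which also restores the C5 acetate) gives the anomeric acetate selenide F3. Methylation on selenium (MeOTf, 2,6-di-tert-butylpyridine) ionises C24 with participation of the C13 acetate; this re-enters the route at the dioxanylium ion 26, hydrolysed to 27.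

2. Step 8. Ring closure may be disfavoured by the strain of the trans-fused bicyclo[5.1.0]octene, so that intermolecular metathesis of the vinyl group takes over. Fallback from 11: ozonolysis of both alkenes (O3, CH2Cl2–MeOH, −78 °C; Me2S) gives the keto aldehyde F4, and an irreversible intramolecular McMurry coupling (TiCl3(DME)1.5, Zn–Cu, DME, reflux, slow addition) forms C18=C24 and returns to 12.

3. Step 14. The ketene may form slowly or dimerise, the hydride may also approach from the C19 side (loss of geometric control), or the enolate may be C-formylated. Fallback from 18: Dess–Martin oxidation to the aldehyde 19 (isolated), enolisation with KN(SiMe3)2/18-crown-6 at −78 °C and O-formylation with formic pivalic anhydride, which should give 24 together with the (Z)-enol formate F5. The isomers are separated, and F5 is returned to 19 by aminolysis (NH3, MeOH, −20 °C) and recycled. The route is rejoined at 24.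

**Further compounds**

F1 | step 15 | tricyclic enol Se-phenyl selenocarbonate (O12–C(=O)–SePh, E) | CC(=O)OC[C@@]12COC/C(=C/OC(=O)[Se]c4ccccc4)[C@H]3C=C(C)CC[C@@H]2[C@H]13
F2 | step 15 | tetracyclic enol lactone (C13=O) with phenylselenyl on C24, C24 epimers | CC(=O)OC[C@@]12COCC3=COC(=O)[C@@H]4[C@H]3[C@@H]1[C@H]2CCC4(C)[Se]c5ccccc5
F3 | step 15 | tetracyclic anomeric acetate with phenylselenyl on C24, C13 anomers and C24 epimers | CC(=O)OC[C@@]12COCC3=COC(OC(C)=O)[C@@H]4[C@H]3[C@@H]1[C@H]2CCC4(C)[Se]c5ccccc5
F4 | step 8 | keto aldehyde from ozonolysis of 11 (C18 = CHO, C24 = methyl ketone) | CC1(C)OCC2(CO1)[C@H]([C@H](C=O)C(C(=O)OC)C(=O)OC)[C@H]2CCC(C)=O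
F5 | step 14 | tricyclic (Z)-enol formate (O12 cis to C9) | CC(=O)OC[C@@]12COC/C(=C\OC=O)[C@H]3C=C(C)CC[C@@H]2[C@H]13
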